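**Retrosynthetic overview**
- The 14-membered ring is the only permanent ring and is closed last, by ring-closing metathesis at C10=C11 of a protecting-group-free seco ester.
- The seco ester comes from one three-component union: the C11–C13 alcohol (as its alkoxide) opens methylketene dimer (C1–C4, carrying C2) to a γ-enolate, which adds to the C5–C10 keto-aldehyde (forms O13–C1 and C4–C5).
- The keto-aldehyde comes from a trans-3,5-dimethyl δ-lactone (temporary ring) by propenyl addition and oxidation; the lactone comes from organocatalytic α-hydroxymethylation of propanal, Wittig olefination and catalyst-controlled hydrogenation.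
- The alcohol comes from a phosphoric-acid-catalysed (Z)-crotylboration of propanal; the dimer (temporary β-lactone) comes from alkaloid-catalysed dimerisation of methylketene, itself made from two molecules of propanoyl chloride.

Assumption: the SMILES is read as the 2R,4S,5R,6S,8S,12S,13S,10E isomer (C1 = lactone carbonyl, C13 = carbinol carbon bearing ethyl; 4,5-syn, 5,6-syn, 6,8-anti, 12,13-syn, 2,4-anti), and commercial prop-1-enylmagnesium bromide is drawn as its E isomer (any Z isomer converges, its CH–CH3 end leaving as propene in the last step).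

**Step 1**
Reactants: 1 propanal; 2 (Z)-crotylboronic acid pinacol ester
Product: 4 (3S,4S)-4-methylhex-5-en-3-ol, via borate ester 3 (not isolated)
Conditions: (R)-TRIP phosphoric acid (5 mol %), 4 Å MS, toluene, −30 °C; then H2O
Reagents that add atoms: none
Why: Chiral phosphoric acid-catalysed crotylboration through a closed chair transition state; the (Z)-boronate gives the 12,13-syn pair and the (R)-acid directs addition to the Re face of 1 (C13 S, C12 S), so the first stereocentres of this branch come from organocatalysis.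

**Step 2**
Reactants: 5 propanoyl chloride (2 equiv; two molecules end up in the product)
Product: 7 (3R,4Z)-4-ethylidene-3-methyloxetan-2-one, via methylketene 6 (not isolated)
Conditions: i-Pr2NEt (2.1 equiv), O-trimethylsilylquinine (5 mol %), CH2Cl2, rt, slow addition of 5; bulb-to-bulb distillation
Reagents that add atoms: propanoyl chloride (second equivalent of 5), CCC(=O)Cl
Why: Each molecule of 5 is dehydrochlorinated to methylketene, and the alkaloid adds to one ketene to give a chiral ammonium enolate that C-acylates a second ketene and lactonises (nucleophile-catalysed asymmetric ketene dimerisation); this sets C2 as R (quinine series) and fixes the (Z)-ethylidene that later becomes the enolate.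

**Step 3**
Reactants: 1 propanal; 8 formaldehyde (37 % aq.); 9 ethyl 2-(triphenylphosphoranylidene)propanoate
Product: 11 ethyl (2E,4S)-5-hydroxy-2,4-dimethylpent-2-enoate, via hydroxy aldehyde 10 (not isolated)
Conditions: (S)-α,α-diphenylprolinol trimethylsilyl ether (10 mol %), pH 7 buffer, toluene, 0 °C → rt; then 9, rt
Reagents that add atoms: none
Why: Enamine-catalysed α-hydroxymethylation (cross-aldol with formaldehyde) sets C6 on the unshielded enamine face, and the labile β-hydroxy aldehyde is trapped at once by an E-selective Wittig olefination.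

**Step 4**
Reactants: 11 ethyl (2E,4S)-5-hydroxy-2,4-dimethylpent-2-enoate
Product: 13 (2E,4S)-5-hydroxy-2,4-dimethylpent-2-enoic acid, via lithium carboxylate 12 (not isolated)
Conditions: LiOH, THF/H2O, rt; then 1 M HCl
Reagents that add atoms: lithium hydroxide, [Li+].[OH-]
Why: Plain ester saponification; the E-alkene keeps the hydroxy acid from lactonising and the stereocentre is not enolisable.

**Step 5**
Reactants: 13 (2E,4S)-5-hydroxy-2,4-dimethylpent-2-enoic acid
Product: 15 (3S,5S)-3,5-dimethyloxan-2-one, via hydroxy acid 14 (not isolated)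
Conditions: H2 (4 atm), Ru(OAc)2[(S)-H8-BINAP] (1 mol %), MeOH, rt; then p-TsOH (cat.), CH2Cl2
Reagents that add atoms: none
Why: Carboxylate-directed asymmetric hydrogenation of an (E)-2-methylalk-2-enoic acid under catalyst control sets C8 anti to C6 (the (S)-ligand is taken to give the 2S acid, by analogy with tiglic acid), and the δ-hydroxy acid then closes to the trans lactone under acid catalysis.

**Step 6**
Reactants: 15 (3S,5S)-3,5-dimethyloxan-2-one; 16 (E)-prop-1-en-1-ylmagnesium bromide
Product: 18 (2E,5S,7S)-8-hydroxy-5,7-dimethyloct-2-en-4-one, via magnesium hemiketalate 17 (not isolated)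
Conditions: THF, −78 °C; sat. aq. NH4Cl at −78 °C
Reagents that add atoms: none
Why: Acyl addition of a Grignard reagent to a δ-lactone stops at the tetrahedral magnesium hemiketalate at −78 °C (as in additions to sugar lactones), which collapses to the enone only on work-up.

**Step 7**
Reactants: 18 (2E,5S,7S)-8-hydroxy-5,7-dimethyloct-2-en-4-one
Product: 19 (2S,4S,6E)-2,4-dimethyl-5-oxooct-6-enal
Conditions: Dess–Martin periodinane, CH2Cl2, 0 °C → rt
Reagents that add atoms: none
Why: Dess–Martin oxidation of the primary alcohol under near-neutral conditions, which leaves both α-stereocentres (C6, C8) and the enone untouched.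

**Step 8**
Reactants: 4 (3S,4S)-4-methylhex-5-en-3-ol; 7 (3R,4Z)-4-ethylidene-3-methyloxetan-2-one; 19 (2S,4S,6E)-2,4-dimethyl-5-oxooct-6-enal
Product: 24 (3S,4S)-4-methylhex-5-en-3-yl (2R,4S,5R,6S,8S,10E)-5-hydroxy-2,4,6,8-tetramethyl-3,9-dioxododec-10-enoate, via lithium alkoxide 20 (not isolated), via lithium enolate 21 (not isolated), via tin enolate 22 (not isolated), via tin aldolate 23 (not isolated)
Conditions: 4, n-BuLi, THF, −78 °C; 7, −78 °C; Sn(OTf)2, −78 °C; 19, −78 → −40 °C; pH 7 buffer at −78 °C
Reagents that add atoms: none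
Why: Proposed new method: alkoxide 20 attacks the strained enol-lactone carbonyl of 7, and acyl–oxygen cleavage releases the ring oxygen as the regiodefined (Z)-γ-enolate 21 of the β-keto ester, a position that cannot be reached by deprotonating the ester and one in which C2–H is not doubly activated, so C2 is kept. Exchange to the divalent-tin enolate 22 is meant to switch facial control from the chelated lithium/titanium mode (2,4-syn) to the tin mode (2,4-anti), while the (Z)-geometry gives 4,5-syn through a closed Zimmerman–Traxler aldol and the enolate bias places the C5 carbinol syn to C6 (Felkin sense) on 19. The closest known reactions are the lithium-amide ring opening of methylketene dimer followed by syn-aldol addition, and the divalent-tin anti,syn aldol of α-methyl-β-keto imides.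

**Step 9**
Reactants: 24 (3S,4S)-4-methylhex-5-en-3-yl (2R,4S,5R,6S,8S,10E)-5-hydroxy-2,4,6,8-tetramethyl-3,9-dioxododec-10-enoate
Product: 25 (3R,5S,6R,7S,9S,11E,13S,14S)-14-ethyl-6-hydroxy-3,5,7,9,13-pentamethyl-1-oxacyclotetradec-11-ene-2,4,10-trione (target)
Conditions: second-generation Grubbs catalyst RuCl2(=CHPh)(H2IMes)(PCy3) (10 mol %), CH2Cl2 (1 mM), 40 °C
Reagents that add atoms: none
Why: Ring-closing metathesis; the carbene loads on the terminal vinyl group, closes on the electron-poor propenyl ketone with loss of propene and gives the conjugated E-enone in the 14-membered ring, and the neutral conditions leave C2 alone.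

**Compound list**
1 | propanal | CCC=O | starting material
2 | (Z)-crotylboronic acid pinacol ester, 2-[(2Z)-but-2-en-1-yl]-4,4,5,5-tetramethyl-1,3,2-dioxaborolane | C/C=C\CB1OC(C)(C)C(C)(C)O1 | starting material
3 | 4,4,5,5-tetramethyl-2-{[(3S,4S)-4-methylhex-5-en-3-yl]oxy}-1,3,2-dioxaborolane (borate ester) | CC[C@H](OB1OC(C)(C)C(C)(C)O1)[C@@H](C)C=C | intermediate
4 | (3S,4S)-4-methylhex-5-en-3-ol | CC[C@H](O)[C@@H](C)C=C | intermediate
5 | propanoyl chloride | CCC(=O)Cl | starting material
6 | methylketene (prop-1-en-1-one) | CC=C=O | intermediate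
7 | (3R,4Z)-4-ethylidene-3-methyloxetan-2-one (methylketene dimer) | O=C1[C@H](C)/C(=C/C)O1 | intermediate
8 | formaldehyde | C=O | starting material
9 | ethyl 2-(triphenylphosphoranylidene)propanoate | CCOC(=O)C(C)=P(c1ccccc1)(c1ccccc1)c1ccccc1 | starting material
10 | (2R)-3-hydroxy-2-methylpropanal | OC[C@@H](C)C=O | intermediate
11 | ethyl (2E,4S)-5-hydroxy-2,4-dimethylpent-2-enoate | OC[C@@H](C)/C=C(\C)C(=O)OCC | intermediate
12 | lithium (2E,4S)-5-hydroxy-2,4-dimethylpent-2-enoate | OC[C@@H](C)/C=C(\C)C(=O)[O-].[Li+] | intermediate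
13 | (2E,4S)-5-hydroxy-2,4-dimethylpent-2-enoic acid | OC[C@@H](C)/C=C(\C)C(=O)O | intermediate
14 | (2S,4S)-5-hydroxy-2,4-dimethylpentanoic acid | OC[C@@H](C)C[C@H](C)C(=O)O | intermediate
15 | (3S,5S)-3,5-dimethyloxan-2-one (trans lactone) | C[C@H]1C[C@H](C)COC1=O | intermediate
16 | (E)-prop-1-en-1-ylmagnesium bromide | C/C=C/[Mg]Br | starting material
17 | bromomagnesium (3S,5S)-3,5-dimethyl-2-[(1E)-prop-1-en-1-yl]oxan-2-olate (both C2 epimers) | C[C@H]1C[C@H](C)COC1(O[Mg]Br)/C=C/C | intermediate
18 | (2E,5S,7S)-8-hydroxy-5,7-dimethyloct-2-en-4-one | OC[C@@H](C)C[C@H](C)C(=O)/C=C/C | intermediate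
19 | (2S,4S,6E)-2,4-dimethyl-5-oxooct-6-enal | O=C[C@@H](C)C[C@H](C)C(=O)/C=C/C | intermediate
20 | lithium (3S,4S)-4-methylhex-5-en-3-olate | CC[C@H](O[Li])[C@@H](C)C=C | intermediate
21 | lithium (2Z,4R)-4-methyl-5-{[(3S,4S)-4-methylhex-5-en-3-yl]oxy}-5-oxopent-2-en-3-olate | CC[C@H](OC(=O)[C@H](C)/C(O[Li])=C/C)[C@@H](C)C=C | intermediate
22 | divalent-tin (triflato) enolate corresponding to 21 | CC[C@H](OC(=O)[C@H](C)/C(O[Sn]OS(=O)(=O)C(F)(F)F)=C/C)[C@@H](C)C=C | intermediate
23 | divalent-tin (triflato) C5-aldolate of 24 | CC[C@H](OC(=O)[C@H](C)C(=O)[C@@H](C)[C@H](O[Sn]OS(=O)(=O)C(F)(F)F)[C@@H](C)C[C@H](C)C(=O)/C=C/C)[C@@H](C)C=C | intermediate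
24 | (3S,4S)-4-methylhex-5-en-3-yl (2R,4S,5R,6S,8S,10E)-5-hydroxy-2,4,6,8-tetramethyl-3,9-dioxododec-10-enoate | CC[C@H](OC(=O)[C@H](C)C(=O)[C@@H](C)[C@H](O)[C@@H](C)C[C@H](C)C(=O)/C=C/C)[C@@H](C)C=C | intermediate
25 | (3R,5S,6R,7S,9S,11E,13S,14S)-14-ethyl-6-hydroxy-3,5,7,9,13-pentamethyl-1-oxacyclotetradec-11-ene-2,4,10-trione | CC[C@@H]1OC(=O)[C@H](C)C(=O)[C@@H](C)[C@H](O)[C@@H](C)C[C@H](C)C(=O)/C=C/[C@@H]1C | target

**Step count**
Total: 9 steps. Longest linear sequence: 7 steps (steps 3 to 9).

**Three steps most likely to fail**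

Step 8 (the proposed new step). The risks are incomplete ring opening of 7 by a hindered secondary alkoxide, proton transfer that would scramble C2, an unproven lithium-to-tin exchange, and an aldol in which the enolate bias must override the modest anti-Felkin preference of 19 towards (Z)-enolates. The fallback uses known catalytic reactions, sets out from 19 and 4 and comes back at 24. Aldehyde 19 undergoes a syn-selective Mukaiyama aldol, catalysed by a confined imidodiphosphorimidate Brønsted acid, with (Z)-triethyl(prop-1-en-1-yloxy)silane F1 (from 1, Et3SiCl, Et3N, NaI), giving (2S,3R,4S,6S,8E)-2,4,6-trimethyl-7-oxo-3-(triethylsilyloxy)dec-8-enal F2 with C4 and C5 set. Separately 4 is esterified with pyruvic acid (DCC, DMAP) to (3S,4S)-4-methylhex-5-en-3-yl 2-oxopropanoate F3, condensed with tosylhydrazide to (3S,4S)-4-methylhex-5-en-3-yl 2-(tosylhydrazinylidene)propanoate F4, and treated with DBU to give (3S,4S)-4-methylhex-5-en-3-yl 2-diazopropanoate F5. A Roskamp homologation of F2 with F5, catalysed by a chiral oxazaborolidinium triflimide at −78 °C, forms C2–C3 as the ketone and sets C2 under catalyst control, giving (3S,4S)-4-methylhex-5-en-3-yl (2R,4S,5R,6S,8S,10E)-2,4,6,8-tetramethyl-3,9-dioxo-5-(triethylsilyloxy)dodec-10-enoate F6. HF·pyridine then gives 24.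

Step 5. The ruthenium catalyst may not override the existing stereocentre of 13, which would give the cis lactone or low selectivity. The fallback replaces catalyst-controlled hydrogenation by substrate-controlled enolate alkylation, sets out from 10 (made from 1 and 8 as in step 3) and comes back at 15. Aldehyde 10 is trapped with ethyl (triphenylphosphoranylidene)acetate to give ethyl (2E,4S)-5-hydroxy-4-methylpent-2-enoate F7. Hydrogenation over Pd/C gives ethyl (4S)-5-hydroxy-4-methylpentanoate F8, which is lactonised with p-TsOH to (5S)-5-methyloxan-2-one F9. Lithium diisopropylamide at −78 °C gives the lithium enolate, lithium (3S)-3-methyl-3,4-dihydro-2H-pyran-6-olate F10, and iodomethane enters axially on the half-chair with the C5 methyl equatorial, which gives the 3,5-trans lactone 15.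

Step 9. The free δ-hydroxy-β-keto ester may translactonise to a six-membered keto lactone, rest as a six-membered hemiketal on the C9 ketone, bind ruthenium, or lose C2 integrity before the ring closes. The fallback closes the ring on a silyl-protected seco ester, sets out from 24 and comes back at 25. Treatment of 24 with TBSOTf and 2,6-lutidine at −78 °C gives (3S,4S)-4-methylhex-5-en-3-yl (2R,4S,5R,6S,8S,10E)-5-(tert-butyldimethylsilyloxy)-2,4,6,8-tetramethyl-3,9-dioxododec-10-enoate F11. Ring-closing metathesis under the step 9 conditions gives (3R,5S,6R,7S,9S,11E,13S,14S)-6-(tert-butyldimethylsilyloxy)-14-ethyl-3,5,7,9,13-pentamethyl-1-oxacyclotetradec-11-ene-2,4,10-trione F12, and HF·pyridine releases 25.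

**Further compounds**
F1 | step 8 | (Z)-triethyl(prop-1-en-1-yloxy)silane | C/C=C\O[Si](CC)(CC)CC
F2 | step 8 | (2S,3R,4S,6S,8E)-2,4,6-trimethyl-7-oxo-3-(triethylsilyloxy)dec-8-enal | O=C[C@@H](C)[C@H](O[Si](CC)(CC)CC)[C@@H](C)C[C@H](C)C(=O)/C=C/C
F3 | step 8 | (3S,4S)-4-methylhex-5-en-3-yl 2-oxopropanoate | CC[C@H](OC(=O)C(C)=O)[C@@H](C)C=C
F4 | step 8 | (3S,4S)-4-methylhex-5-en-3-yl 2-(tosylhydrazinylidene)propanoate | CC[C@H](OC(=O)C(C)=NNS(=O)(=O)c1ccc(C)cc1)[C@@H](C)C=C
F5 | step 8 | (3S,4S)-4-methylhex-5-en-3-yl 2-diazopropanoate | CC[C@H](OC(=O)C(C)=[N+]=[N-])[C@@H](C)C=C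
F6 | step 8 | (3S,4S)-4-methylhex-5-en-3-yl (2R,4S,5R,6S,8S,10E)-2,4,6,8-tetramethyl-3,9-dioxo-5-(triethylsilyloxy)dodec-10-enoate | CC[C@H](OC(=O)[C@H](C)C(=O)[C@@H](C)[C@H](O[Si](CC)(CC)CC)[C@@H](C)C[C@H](C)C(=O)/C=C/C)[C@@H](C)C=C
F7 | step 5 | ethyl (2E,4S)-5-hydroxy-4-methylpent-2-enoate | OC[C@@H](C)/C=C/C(=O)OCC
F8 | step 5 | ethyl (4S)-5-hydroxy-4-methylpentanoate | OC[C@@H](C)CCC(=O)OCC
F9 | step 5 | (5S)-5-methyloxan-2-one | C[C@H]1CCC(=O)OC1
F10 | step 5 | lithium (3S)-3-methyl-3,4-dihydro-2H-pyran-6-olate | C[C@H]1CC=C(O[Li])OC1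
F11 | step 9 | (3S,4S)-4-methylhex-5-en-3-yl (2R,4S,5R,6S,8S,10E)-5-(tert-butyldimethylsilyloxy)-2,4,6,8-tetramethyl-3,9-dioxododec-10-enoate | CC[C@H](OC(=O)[C@H](C)C(=O)[C@@H](C)[C@H](O[Si](C)(C)C(C)(C)C)[C@@H](C)C[C@H](C)C(=O)/C=C/C)[C@@H](C)C=C
F12 | step 9 | (3R,5S,6R,7S,9S,11E,13S,14S)-6-(tert-butyldimethylsilyloxy)-14-ethyl-3,5,7,9,13-pentamethyl-1-oxacyclotetradec-11-ene-2,4,10-trione | CC[C@@H]1OC(=O)[C@H](C)C(=O)[C@@H](C)[C@H](O[Si](C)(C)C(C)(C)C)[C@@H](C)C[C@H](C)C(=O)/C=C/[C@@H]1C
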